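**Strategy.** Ring A of the trans-hydrindane (C3a–C4–C5–C6–C7–C7a) hides an isobutene unit, C4(Me)2–C5H2. The route therefore builds an acyclic (4E,8Z)-dienal that already holds C6, C7, C7a, C3a, C3, C2 and C1, and lets an organocatalytic SOMO radical-polar crossover annulation insert isobutene: the α-formyl radical cation at C6 captures the CH2 end (C5–C6), the derived C4 cation closes ring A on the E-alkene (C3a–C4), and an allylsilane closes ring B. One operation sets C1, C3a and C7a; the temporary formyl group on C6 relays the catalyst chirality and is then excised. The lactone side chain follows by auxiliary-controlled conjugate addition and aldol reactions.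

Key step: step 6

Remark on numbering: hydrindane carbons are numbered as in octahydro-1H-indene (C1–C7a); ring A is the six-membered ring, ring B the five-membered ring.
Assumption: the (2S,5S)-imidazolidinone is taken to leave the Si face of the SOMO-activated enamine carbon open, so it is used to set 6S (if the sense proves opposite, the other catalyst enantiomer is used); tert-butyl glyoxylate is taken as a commercial reagent.

Step 1
Reactants: 1 methacrolein (2-methylprop-2-enal); 2 2-(2-bromoethyl)-1,3-dioxolane
Product: 4 1-(1,3-dioxolan-2-yl)-4-methylpent-4-en-3-ol (racemic), via Grignard reagent 3 (not isolated)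
Conditions: Mg, THF, 25–30 °C; then 1, −78 → 0 °C; aq. NH4Cl
Reagents that add atoms: none
Why: Grignard 1,2-addition, in which the acetal-protected Grignard reagent 3 attacks the aldehyde carbonyl of the enal and not its β-carbon; the racemic carbinol centre is erased in step 2.

Step 2
Reactants: 4; 5 triethyl orthoacetate
Product: 6 ethyl (4E)-7-(1,3-dioxolan-2-yl)-4-methylhept-4-enoate
Conditions: 5 (5 equiv), EtCO2H (cat.), 140 °C, EtOH distilled off
Reagents that add atoms: none
Why: Johnson–Claisen rearrangement through a chair transition state with the carbinol substituent equatorial, which should give the E-trisubstituted C7a=C3a alkene and add the ester carbon (future formyl carbon) and C6.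

Step 3
Reactants: 6
Product: 7 ethyl (4E)-4-methyl-8-oxooct-4-enoate
Conditions: 1 M HCl, THF, rt
Reagents that add atoms: water, O
Why: Acid-catalysed acetal hydrolysis frees the aldehyde that becomes C1, while the ethyl ester and the trisubstituted alkene are inert to dilute aqueous acid at room temperature.

Step 4
Reactants: 7
Product: 8 ethyl (4E,8Z)-4-methyl-10-(trimethylsilyl)deca-4,8-dienoate
Conditions: Ph3PCH3Br, n-BuLi, THF, 0 °C; Me3SiCH2I, rt; n-BuLi, −78 °C; then 7, −78 °C → rt
Reagents that add atoms: methyltriphenylphosphonium bromide, C[P+](c1ccccc1)(c1ccccc1)c1ccccc1.[Br-]; (iodomethyl)trimethylsilane, C[Si](C)(C)CI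
Why: Wittig olefination with the β-silyl ylide, a non-stabilised ylide that reacts with the aldehyde far faster than with the ester and should give mainly the Z-allylsilane.

Step 5
Reactants: 8
Product: 9 (4E,8Z)-4-methyl-10-(trimethylsilyl)deca-4,8-dienal
Conditions: i-Bu2AlH (1.05 equiv), CH2Cl2, −78 °C; Rochelle salt work-up
Reagents that add atoms: none
Why: Low-temperature hydride reduction of the ester stops at the aluminium hemiacetal, which collapses to the aldehyde on work-up; the allylsilane and the alkenes do not react.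

Step 6
Reactants: 9; 10 2-methylpropene (isobutene)
Product: 13 (1R,3aS,6S,7aR)-1-ethenyl-4,4,7a-trimethyloctahydro-1H-indene-6-carbaldehyde, via iminium tertiary cation 11 (not isolated), via monocyclic cation 12 (not isolated)
Conditions: 9 added over 6 h to (2S,5S)-5-benzyl-2-tert-butyl-3-methylimidazolidin-4-one·CF3CO2H (20 mol %), Fe(phen)3(SbF6)3 (2.5 equiv), Na2HPO4 (2.5 equiv), H2O (3 equiv), 10 (30 equiv), acetone, −30 °C
Reagents that add atoms: water, O
Why: Proposed new method: the enamine of 9 is oxidised by the trivalent iron complex to a radical cation whose C6 adds to the CH2 end of isobutene (C5–C6), the tertiary C4 radical is oxidised to cation 11, 11 closes ring A by 6-endo-trig chair attack on C3a of the E-alkene (C3a–C4) to give 12, and the C7a cation of 12 is trapped 5-exo-trig by the Z-allylsilane (ring B, loss of the silyl group) before the iminium ion is hydrolysed. The closest known reaction types are the SOMO-catalysed formal [4+2] annulation of aldehydes that carry a tethered π-nucleophile with styrenes and the allylsilane-terminated cationic polyene bicyclisation to trans-hydrindanes; not yet shown are an unactivated 1,1-disubstituted alkene as the intermolecular partner and an alkene–allylsilane relay as the cation trap. C6 is set by the catalyst, whose benzyl group shields one face of the radical cation; C3a and C7a are set by anti addition across the E-trisubstituted alkene (trans ring fusion) in the chair that keeps the C6 iminium substituent equatorial and away from the axial methyl groups on C4 and C7a, so that 6S should be relayed to 3aS and 7aR; C1 is set in the ring B closure, which should place the vinyl group cis to the 7a-methyl group as in related steroid ring D closures. The step needs the radical cation to choose isobutene over an allylsilane: every intramolecular closure from C6 is ruled out by the E-alkene (three-, four- or trans-seven-membered rings), and the bimolecular allylation is held back by the large excess of isobutene and the slow addition of 9. It also needs the C4 cation to cyclise before it eliminates or adds a second isobutene, which the intramolecular attack on a trisubstituted alkene should secure, and any C1 epimer formed is corrected later by equilibration of ketone 15.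

Step 7
Reactants: 13
Product: 14 (1S,3aS,6S,7aS)-1-acetyl-4,4,7a-trimethyloctahydro-1H-indene-6-carbaldehyde
Conditions: PdCl2 (10 mol %), CuCl (1 equiv), O2 (1 atm), DMF/H2O (7:1), rt
Reagents that add atoms: water, O
Why: Tsuji–Wacker oxidation, in which Markovnikov hydroxypalladation of the terminal vinyl group gives the methyl ketone and the aldehyde is carried through unchanged.

Step 8
Reactants: 14
Product: 15 1-[(1S,3aS,7aS)-4,4,7a-trimethyloctahydro-1H-inden-1-yl]ethan-1-one
Conditions: Rh(dppp)2Cl (5 mol %), diglyme, 160 °C; then K2CO3, MeOH, rt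
Reagents that add atoms: none
Why: Rhodium-catalysed decarbonylation (Tsuji–Wilkinson type) removes the relay formyl group and leaves C6 as CH2, the ketone being inert, and the carbonate treatment lets C1 settle in the more stable configuration with the acetyl group cis to the 7a-methyl group, as in 20-oxopregnanes.

Step 9
Reactants: 15
Product: 16 N'-{1-[(1S,3aS,7aS)-4,4,7a-trimethyloctahydro-1H-inden-1-yl]ethylidene}-2,4,6-tri(propan-2-yl)benzenesulfonohydrazide
Conditions: 2,4,6-(i-Pr)3C6H2SO2NHNH2, HCl (cat.), THF, rt
Reagents that add atoms: 2,4,6-tri(propan-2-yl)benzenesulfonohydrazide, CC(C)c1cc(C(C)C)c(S(=O)(=O)NN)c(C(C)C)c1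
Why: Hydrazone condensation of the methyl ketone gives the substrate for a Shapiro reaction; no stereocentre is formed.

Step 10
Reactants: 17 (4S)-4-benzyl-1,3-oxazolidin-2-one; 18 acryloyl chloride
Product: 19 (4S)-4-benzyl-3-(prop-2-enoyl)-1,3-oxazolidin-2-one
Conditions: Et3N, LiCl, THF, 0 °C → rt
Reagents that add atoms: none
Why: N-Acylation of the oxazolidinone by the acid chloride under LiCl/Et3N activation gives the acryloyl imide without touching the stereocentre.

Step 11
Reactants: 19; 20 tert-butyl(dimethyl)(prop-2-en-1-yloxy)silane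
Product: 21 (4S)-4-benzyl-3-[(2E)-4-{[tert-butyl(dimethyl)silyl]oxy}but-2-enoyl]-1,3-oxazolidin-2-one
Conditions: 20 (3 equiv), second-generation Hoveyda–Grubbs catalyst (5 mol %), CH2Cl2, 40 °C
Reagents that add atoms: none
Why: Olefin cross-metathesis between the electron-poor acryloyl imide and an excess of the allyl silyl ether should give the E-enoyl imide selectively with loss of ethene.

Step 12
Reactants: 16; 21
Product: 24 (4S)-4-benzyl-3-[(3R)-3-({[tert-butyl(dimethyl)silyl]oxy}methyl)-4-[(1R,3aS,7aS)-4,4,7a-trimethyloctahydro-1H-inden-1-yl]pent-4-enoyl]-1,3-oxazolidin-2-one, via vinyllithium 22 (not isolated), via vinylmagnesium bromide 23 (not isolated)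
Conditions: n-BuLi (2.1 equiv), THF, −78 → 0 °C; MgBr2·OEt2, −78 °C; CuBr·SMe2 (30 mol %), 21 (1.2 equiv), THF/Me2S, −40 → −15 °C; aq. NH4Cl
Reagents that add atoms: none
Why: Shapiro reaction (deprotonation at the methyl group, loss of sulfinate and N2) gives the 1-substituted vinyllithium, and after transmetalation the copper-catalysed conjugate addition to the magnesium-chelated s-cis enoyl imide occurs on the face opposite the benzyl group, which should set 3R at the new stereocentre.

Step 13
Reactants: 24; 25 tert-butyl 2-oxoacetate (tert-butyl glyoxylate)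
Product: 27 tert-butyl (2S,3S,4R)-3-{[(4S)-4-benzyl-2-oxo-1,3-oxazolidin-3-yl]carbonyl}-4-({[tert-butyl(dimethyl)silyl]oxy}methyl)-2-hydroxy-5-[(1R,3aS,7aS)-4,4,7a-trimethyloctahydro-1H-inden-1-yl]hex-5-enoate, via boron Z-enolate 26 (not isolated)
Conditions: Bu2BOTf, i-Pr2NEt, CH2Cl2, 0 °C; 25, −78 → 0 °C; pH 7 buffer, MeOH, H2O2, 0 °C
Reagents that add atoms: none
Why: Evans syn aldol reaction, in which the Z-boron enolate reacts through a Zimmerman–Traxler chair on the face opposite the benzyl group and so sets the imide-bearing carbon (future lactone C4) and the carbinol carbon (future lactone C3) with the syn relationship that becomes trans in the lactone.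

Step 14
Reactants: 27
Product: 28 tert-butyl (2S,3R,4R)-4-({[tert-butyl(dimethyl)silyl]oxy}methyl)-2-hydroxy-3-(hydroxymethyl)-5-[(1R,3aS,7aS)-4,4,7a-trimethyloctahydro-1H-inden-1-yl]hex-5-enoate
Conditions: LiBH4 (2 equiv), MeOH (2 equiv), THF, −10 → 0 °C
Reagents that add atoms: none
Why: Hydride reduction of the activated N-acyl oxazolidinone carbonyl releases the auxiliary and gives the primary alcohol, the hindered tert-butyl ester and the silyl ether reacting more slowly; no stereocentre changes.

Step 15
Reactants: 28
Product: 29 (3S,4R)-3-hydroxy-4-{(2R)-1-hydroxy-3-[(1R,3aS,7aS)-4,4,7a-trimethyloctahydro-1H-inden-1-yl]but-3-en-2-yl}oxolan-2-one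
Conditions: CF3CO2H/CH2Cl2 (1:4), H2O (2 equiv), 0 °C → rt; aq. NaHCO3
Reagents that add atoms: none
Why: Acid-mediated lactonisation of the γ-hydroxy tert-butyl ester closes the five-membered lactone (favoured over the six-membered alternative through the other primary oxygen) and the same acid cleaves the primary silyl ether; the stereocentres are untouched.

Step 16
Reactants: 29
Product: 30 [(2R)-2-[(3R,4S)-4-hydroxy-5-oxooxolan-3-yl]-3-[(1R,3aS,7aS)-4,4,7a-trimethyloctahydro-1H-inden-1-yl]but-3-en-1-yl] acetate (CNP0252518.2)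
Conditions: AcCl (1.05 equiv), 2,4,6-collidine, CH2Cl2, −78 °C
Reagents that add atoms: acetyl chloride, CC(Cl)=O
Why: Base-buffered O-acylation at low temperature discriminates the primary hydroxyl from the hindered, less nucleophilic α-hydroxy lactone hydroxyl and should give the target monoacetate.

**Compound list**

1 | methacrolein (2-methylprop-2-enal) | C=C(C)C=O | starting material
2 | 2-(2-bromoethyl)-1,3-dioxolane | BrCCC1OCCO1 | starting material
3 | [2-(1,3-dioxolan-2-yl)ethyl]magnesium bromide | Br[Mg]CCC1OCCO1 | intermediate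
4 | 1-(1,3-dioxolan-2-yl)-4-methylpent-4-en-3-ol (racemic) | C=C(C)C(O)CCC1OCCO1 | intermediate
5 | triethyl orthoacetate | CCOC(C)(OCC)OCC | starting material
6 | ethyl (4E)-7-(1,3-dioxolan-2-yl)-4-methylhept-4-enoate | CCOC(=O)CC/C(C)=C/CCC1OCCO1 | intermediate
7 | ethyl (4E)-4-methyl-8-oxooct-4-enoate | CCOC(=O)CC/C(C)=C/CCC=O | intermediate
8 | ethyl (4E,8Z)-4-methyl-10-(trimethylsilyl)deca-4,8-dienoate | CCOC(=O)CC/C(C)=C/CC/C=C\C[Si](C)(C)C | intermediate
9 | (4E,8Z)-4-methyl-10-(trimethylsilyl)deca-4,8-dienal | O=CCC/C(C)=C/CC/C=C\C[Si](C)(C)C | intermediate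
10 | 2-methylpropene (isobutene) | CC(C)=C | starting material
11 | open-chain dication: iminium ion of the (2S,5S)-imidazolidinone with the (2S)-configured dienal that carries a 2-methylpropan-2-ylium-1-yl group on its α-carbon (C6); cation at C4 | CC(C)(C)[C@H]1[N+](=C[C@@H](C[C+](C)C)C/C(C)=C/CC/C=C\C[Si](C)(C)C)[C@@H](Cc2ccccc2)C(=O)N1C | intermediate
12 | monocyclic dication: ring A closed, iminium substituent equatorial on C6, (3Z)-5-(trimethylsilyl)pent-3-enyl chain on C3a, tertiary cation at C7a | CC(C)(C)[C@H]1[N+](=C[C@H]2CC(C)(C)[C@H](CC/C=C\C[Si](C)(C)C)[C+](C)C2)[C@@H](Cc3ccccc3)C(=O)N1C | intermediate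
13 | (1R,3aS,6S,7aR)-1-ethenyl-4,4,7a-trimethyloctahydro-1H-indene-6-carbaldehyde (trans ring fusion, vinyl cis to 7a-methyl, formyl equatorial) | C=C[C@H]1CC[C@H]2C(C)(C)C[C@H](C=O)C[C@]12C | intermediate
14 | (1S,3aS,6S,7aS)-1-acetyl-4,4,7a-trimethyloctahydro-1H-indene-6-carbaldehyde | CC(=O)[C@H]1CC[C@H]2C(C)(C)C[C@H](C=O)C[C@]12C | intermediate
15 | 1-[(1S,3aS,7aS)-4,4,7a-trimethyloctahydro-1H-inden-1-yl]ethan-1-one | CC(=O)[C@H]1CC[C@H]2C(C)(C)CCC[C@]12C | intermediate
16 | 2,4,6-tri(propan-2-yl)benzenesulfonyl hydrazone of 15 | CC(=NNS(=O)(=O)c1c(C(C)C)cc(C(C)C)cc1C(C)C)[C@H]1CC[C@H]2C(C)(C)CCC[C@]12C | intermediate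
17 | (4S)-4-benzyl-1,3-oxazolidin-2-one | O=C1N[C@@H](Cc2ccccc2)CO1 | starting material
18 | acryloyl chloride | C=CC(Cl)=O | starting material
19 | (4S)-4-benzyl-3-(prop-2-enoyl)-1,3-oxazolidin-2-one | C=CC(=O)N1[C@@H](Cc2ccccc2)COC1=O | intermediate
20 | tert-butyl(dimethyl)(prop-2-en-1-yloxy)silane | C=CCO[Si](C)(C)C(C)(C)C | starting material
21 | (4S)-4-benzyl-3-[(2E)-4-{[tert-butyl(dimethyl)silyl]oxy}but-2-enoyl]-1,3-oxazolidin-2-one | CC(C)(C)[Si](C)(C)OC/C=C/C(=O)N1[C@@H](Cc2ccccc2)COC1=O | intermediate
22 | {1-[(1R,3aS,7aR)-4,4,7a-trimethyloctahydro-1H-inden-1-yl]ethenyl}lithium (ring configuration as in 15) | [Li]C(=C)[C@H]1CC[C@H]2C(C)(C)CCC[C@]12C | intermediate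
23 | {1-[(1S,3aS,7aS)-4,4,7a-trimethyloctahydro-1H-inden-1-yl]ethenyl}magnesium bromide | Br[Mg]C(=C)[C@H]1CC[C@H]2C(C)(C)CCC[C@]12C | intermediate
24 | (4S)-4-benzyl-3-[(3R)-3-({[tert-butyl(dimethyl)silyl]oxy}methyl)-4-[(1R,3aS,7aS)-4,4,7a-trimethyloctahydro-1H-inden-1-yl]pent-4-enoyl]-1,3-oxazolidin-2-one | O=C(C[C@@H](CO[Si](C)(C)C(C)(C)C)C(=C)[C@H]1CC[C@H]2C(C)(C)CCC[C@]12C)N1[C@@H](Cc2ccccc2)COC1=O | intermediate
25 | tert-butyl 2-oxoacetate (tert-butyl glyoxylate) | CC(C)(C)OC(=O)C=O | starting material
26 | dibutylboron Z-enolate of 24 | CCCCB(CCCC)O/C(N1[C@@H](Cc2ccccc2)COC1=O)=C\[C@@H](CO[Si](C)(C)C(C)(C)C)C(=C)[C@H]1CC[C@H]2C(C)(C)CCC[C@]12C | intermediate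
27 | tert-butyl (2S,3S,4R)-3-{[(4S)-4-benzyl-2-oxo-1,3-oxazolidin-3-yl]carbonyl}-4-({[tert-butyl(dimethyl)silyl]oxy}methyl)-2-hydroxy-5-[(1R,3aS,7aS)-4,4,7a-trimethyloctahydro-1H-inden-1-yl]hex-5-enoate | CC(C)(C)OC(=O)[C@@H](O)[C@@H](C(=O)N1[C@@H](Cc2ccccc2)COC1=O)[C@@H](CO[Si](C)(C)C(C)(C)C)C(=C)[C@H]1CC[C@H]2C(C)(C)CCC[C@]12C | intermediate
28 | tert-butyl (2S,3R,4R)-4-({[tert-butyl(dimethyl)silyl]oxy}methyl)-2-hydroxy-3-(hydroxymethyl)-5-[(1R,3aS,7aS)-4,4,7a-trimethyloctahydro-1H-inden-1-yl]hex-5-enoate | CC(C)(C)OC(=O)[C@@H](O)[C@@H](CO)[C@@H](CO[Si](C)(C)C(C)(C)C)C(=C)[C@H]1CC[C@H]2C(C)(C)CCC[C@]12C | intermediate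
29 | (3S,4R)-3-hydroxy-4-{(2R)-1-hydroxy-3-[(1R,3aS,7aS)-4,4,7a-trimethyloctahydro-1H-inden-1-yl]but-3-en-2-yl}oxolan-2-one | C=C([C@H]1CC[C@H]2C(C)(C)CCC[C@]12C)[C@H](CO)[C@@H]1COC(=O)[C@H]1O | intermediate
30 | [(2R)-2-[(3R,4S)-4-hydroxy-5-oxooxolan-3-yl]-3-[(1R,3aS,7aS)-4,4,7a-trimethyloctahydro-1H-inden-1-yl]but-3-en-1-yl] acetate | C=C([C@H]1CC[C@H]2C(C)(C)CCC[C@]12C)[C@H](COC(C)=O)[C@@H]1COC(=O)[C@H]1O | target

**Step count.** 16 steps in total. The longest linear sequence is 14 steps (steps 1–9, then 12–16); steps 10 and 11 make imide 21.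

**Steps most likely to fail**

Step 6 (the proposed new method). The radical cation may be captured by the allylsilane of a second molecule instead of by isobutene. The tertiary cations may be quenched by water before the rings close. The relay from C6 may be too weak to fix the ring enantiomer series. The fallback uses known chemistry and makes the two ring A bonds in separate operations. It sets out from 9. Wittig olefination of 9 with isopropylidenetriphenylphosphorane should give trimethyl[(2Z,6E)-7,11-dimethyldodeca-2,6,10-trien-1-yl]silane F1, in which the formyl carbon of 9 has become C5. Protonation of its terminal trisubstituted alkene by a Lewis-acid-assisted chiral Brønsted acid (SnCl4 with a BINOL monoether, CH2Cl2, −78 °C) should start an allylsilane-terminated cationic polyene bicyclisation to (1R,3aS,7aR)-1-ethenyl-4,4,7a-trimethyloctahydro-1H-indene F2. Wacker oxidation of F2 under the conditions of step 7 should then give ketone 15, where the fallback comes back to the route; no formyl group is present, so step 8 is not needed. If the asymmetric protonation is not selective enough, racemic material is carried to 24, where the auxiliary turns the two ring series into separable diastereomers.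

Step 12. Transfer of the hindered, α-branched alkenyl group from copper may be slow, so that attack of the Grignard reagent on the imide carbonyl groups or its protonation by the solvent takes over, and incomplete chelation may erode the facial control. The fallback replaces the organolithium route by boron and rhodium chemistry. It sets out from 15. Kinetic enolisation at the methyl group (KN(SiMe3)2, PhNTf2, THF, −78 °C) should give 1-[(1S,3aS,7aS)-4,4,7a-trimethyloctahydro-1H-inden-1-yl]ethenyl trifluoromethanesulfonate F3. Miyaura borylation (bis(pinacolato)diboron, Pd(dppf)Cl2, KOPh, toluene, 50 °C) should give 4,4,5,5-tetramethyl-2-{1-[(1R,3aS,7aR)-4,4,7a-trimethyloctahydro-1H-inden-1-yl]ethenyl}-1,3,2-dioxaborolane F4. Rhodium-catalysed 1,4-addition of F4 to 21 (Hayashi–Miyaura reaction, [Rh(OH)(cod)]2 with the BINAP enantiomer that matches the auxiliary, dioxane/H2O, 50 °C) should give 24, where the fallback comes back to the route.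

Step 8. At 160 °C the secondary alkylrhodium intermediate may undergo β-hydride elimination to ring A alkenes, or turnover may stall at the hindered aldehyde. The fallback removes the carbon by radical decarboxylation instead. It sets out from 14. Pinnick oxidation (NaClO2, NaH2PO4, 2-methylbut-2-ene, t-BuOH/H2O) should give (1S,3aS,6S,7aS)-1-acetyl-4,4,7a-trimethyloctahydro-1H-indene-6-carboxylic acid F5. Activation with oxalyl chloride and reaction with sodium 2-thioxopyridin-1(2H)-olate should give the Barton ester 2-thioxopyridin-1(2H)-yl (1S,3aS,6S,7aS)-1-acetyl-4,4,7a-trimethyloctahydro-1H-indene-6-carboxylate F6. Photolysis of F6 with t-BuSH (Barton decarboxylation) should give ketone 15, where the fallback comes back to the route.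

Further compounds
F1 | step 6 | trimethyl[(2Z,6E)-7,11-dimethyldodeca-2,6,10-trien-1-yl]silane | CC(C)=CCC/C(C)=C/CC/C=C\C[Si](C)(C)C
F2 | step 6 | (1R,3aS,7aR)-1-ethenyl-4,4,7a-trimethyloctahydro-1H-indene | C=C[C@H]1CC[C@H]2C(C)(C)CCC[C@]12C
F3 | step 12 | 1-[(1S,3aS,7aS)-4,4,7a-trimethyloctahydro-1H-inden-1-yl]ethenyl trifluoromethanesulfonate | C=C(OS(=O)(=O)C(F)(F)F)[C@H]1CC[C@H]2C(C)(C)CCC[C@]12C
F4 | step 12 | 4,4,5,5-tetramethyl-2-{1-[(1R,3aS,7aR)-4,4,7a-trimethyloctahydro-1H-inden-1-yl]ethenyl}-1,3,2-dioxaborolane | C=C(B1OC(C)(C)C(C)(C)O1)[C@H]1CC[C@H]2C(C)(C)CCC[C@]12C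
F5 | step 8 | (1S,3aS,6S,7aS)-1-acetyl-4,4,7a-trimethyloctahydro-1H-indene-6-carboxylic acid | CC(=O)[C@H]1CC[C@H]2C(C)(C)C[C@H](C(=O)O)C[C@]12C
F6 | step 8 | 2-thioxopyridin-1(2H)-yl (1S,3aS,6S,7aS)-1-acetyl-4,4,7a-trimethyloctahydro-1H-indene-6-carboxylate | CC(=O)[C@H]1CC[C@H]2C(C)(C)C[C@H](C(=O)On3ccccc3=S)C[C@]12C
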